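**Retrosynthetic overview** (target numbered as 2,3,7-trioxabicyclo[4.3.0]nonan-8-one: C1 = peroxy CH, C4 = peroxy quaternary carbon, C5 = CH2, C6 = lactone quaternary carbon, C8 = C=O, C9 = CH2)
1. Target 15 ⇐ methoxy peroxyketal 14 (C4–CH3 made last, by axial methyl transfer to the bicyclic peroxycarbenium ion) ⇐ open-chain α-methoxy hydroperoxide 12 (O2–C1 peroxy-Michael closes the 1,2-dioxane, then O7–C8 lactonization).
2. 12 ⇐ keto enoate 11 ⇐ oxolane 9, by retro-oxa-Michael opening of the C1–O bond and oxidation of the C4 carbinol; the oxolane is a temporary ring.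
3. 9 ⇐ keto β-alkoxyacrylate 8, by a samarium-diiodide ketyl–olefin cyclization that forms the C1–C6 bond.
4. Enabling feature: C4 and C6 are 1,3-related through C5 and both carry oxygen. With C4 held as a secondary carbinol, its oxygen carries C1, C9 and C8 as a β-alkoxyacrylate, so the ketyl at C6 reaches C1 in a 5-exo closure and the C4 stereocentre is relayed to C6 before it is oxidized away.
5. 8 ⇐ (R)-homoallylic alcohol 5 + methyl propiolate 6 (oxa-Michael, Wacker); 5 ⇐ 11-phenylundecanal 3 (Brown allylation). Ring order: oxolane (step 5, temporary), then 1,2-dioxane and γ-lactone (both step 9).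

Key step: step 5

Remark: 11-phenylundecanoic acid and (−)-B-allyldiisopinocampheylborane are taken as commercial.

Step 1
Reactants: 1 11-phenylundecanoic acid
Product: 3 11-phenylundecanal, via acyl chloride 2 (not isolated)
Conditions: (COCl)2, DMF (cat.), CH2Cl2, 0 °C to rt; concentrate; LiAlH(OtBu)3, THF, −78 °C
Reagents that add atoms: none
Why: Acyl chloride formation followed by hydride transfer from the hindered alkoxyaluminate at low temperature should stop at the aldehyde (partial reduction of an acid chloride); no stereocentre is involved.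

Step 2
Reactants: 3 11-phenylundecanal
Product: 5 (R)-14-phenyltetradec-1-en-4-ol, via borinate ester 4 (not isolated)
Conditions: (−)-Ipc2B(allyl), Et2O, −78 °C; then NaOH, H2O2, 0 °C to rt
Reagents that add atoms: (−)-B-allyldiisopinocampheylborane, C=CCB([C@@H]1C[C@@H]2C[C@H]([C@H]1C)C2(C)C)[C@@H]1C[C@@H]2C[C@H]([C@H]1C)C2(C)C
Why: Brown allylation: allyl transfer through a chair-like six-membered transition state, in which the (+)-α-pinene-derived isopinocampheyl groups leave the si face of the unbranched aldehyde open, should set the (R)-carbinol (future C4, a temporary stereocentre).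

Step 3
Reactants: 5 (R)-14-phenyltetradec-1-en-4-ol; 6 methyl propiolate
Product: 7 methyl (E)-3-{[(4R)-14-phenyltetradec-1-en-4-yl]oxy}prop-2-enoate
Conditions: N-methylmorpholine, CH2Cl2, rt
Reagents that add atoms: none
Why: Amine-catalysed oxa-Michael addition of the secondary alcohol to the propiolate should give the (E)-β-alkoxyacrylate; the carbinol centre is not touched.

Step 4
Reactants: 7 methyl (E)-3-{[(4R)-14-phenyltetradec-1-en-4-yl]oxy}prop-2-enoate
Product: 8 methyl (E)-3-{[(4R)-2-oxo-14-phenyltetradecan-4-yl]oxy}prop-2-enoate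
Conditions: PdCl2 (10 mol %), CuCl, O2 (1 atm), DMF–H2O (7:1), rt
Reagents that add atoms: water (O)
Why: Wacker oxidation (Markovnikov hydroxypalladation of the terminal alkene, then β-hydride elimination) should give the methyl ketone, while the conjugated, donor-substituted acrylate is left alone.

Step 5
Reactants: 8 methyl (E)-3-{[(4R)-2-oxo-14-phenyltetradecan-4-yl]oxy}prop-2-enoate
Product: 9 methyl 2-[(2S,3R,5R)-3-hydroxy-3-methyl-5-(10-phenyldecyl)oxolan-2-yl]acetate
Conditions: SmI2 (3 equiv), MeOH (3 equiv), THF, 0 °C
Reagents that add atoms: none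
Why: Samarium diiodide should reduce the methyl ketone to a samarium ketyl, which adds 5-exo-trig to the β-carbon of the tethered (E)-β-alkoxyacrylate; a second electron transfer and protonation by methanol give the ester, so the C1–C6 bond of the target and the oxolane ring form together. The closest known reaction type is the samarium-diiodide reductive cyclization of aldehydes and methyl ketones onto β-alkoxyacrylates, established for oxanes and oxepanes and applied here to a tether one atom shorter. The ring should close through a chair-like 5-exo transition state with the 10-phenyldecyl group pseudo-equatorial, which places the acetate arm cis to it (2,5-cis), while the samarium-bound ketyl oxygen turns away from the acrylate so that hydroxyl and acetate arm end up trans (2,3-trans). The quaternary carbinol carbon C3 of the oxolane (C6 of the target) is thus controlled by the existing (R)-carbinol and should be (R); C2 should be (S) but is erased in step 6. The step needs reduction of the ketone before the acrylate and exo closure: the electron-rich β-alkoxyacrylate is harder to reduce than the ketone, and the nucleophilic ketyl is polarity-matched to the acrylate β-carbon.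

Step 6
Reactants: 9 methyl 2-[(2S,3R,5R)-3-hydroxy-3-methyl-5-(10-phenyldecyl)oxolan-2-yl]acetate
Product: 10 methyl (2E,4R,6R)-4,6-dihydroxy-4-methyl-16-phenylhexadec-2-enoate
Conditions: LiN(SiMe3)2 (2.5 equiv), THF, −78 to −20 °C; AcOH, −78 °C
Reagents that add atoms: none
Why: Ester enolization and E1cB expulsion of the ring oxygen (retro-oxa-Michael) should open the oxolane to the (E)-enoate, freeing the secondary carbinol and erasing the oxolane C2 centre; the quaternary carbinol is not touched.

Step 7
Reactants: 10 methyl (2E,4R,6R)-4,6-dihydroxy-4-methyl-16-phenylhexadec-2-enoate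
Product: 11 methyl (2E,4R)-4-hydroxy-4-methyl-6-oxo-16-phenylhexadec-2-enoate
Conditions: Dess–Martin periodinane, CH2Cl2, rt
Reagents that add atoms: none
Why: Dess–Martin oxidation should convert only the secondary alcohol, because the tertiary allylic alcohol has no carbinol hydrogen; the temporary stereocentre is removed here.

Step 8
Reactants: 11 methyl (2E,4R)-4-hydroxy-4-methyl-6-oxo-16-phenylhexadec-2-enoate
Product: 12 methyl (2E,4R)-6-hydroperoxy-4-hydroxy-6-methoxy-4-methyl-16-phenylhexadec-2-enoate
Conditions: urea–H2O2, Sc(OTf)3 (10 mol %), MeOH, rt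
Reagents that add atoms: hydrogen peroxide (OO), used as its urea adduct; methanol (CO)
Why: Lewis-acid-catalysed perketalization of a ketone with hydrogen peroxide in methanol (known for keto enoates) should give the α-methoxy hydroperoxide as both ketal epimers, which does not matter because this centre is ionized in step 10.

Step 9
Reactants: 12 methyl (2E,4R)-6-hydroperoxy-4-hydroxy-6-methoxy-4-methyl-16-phenylhexadec-2-enoate
Product: 14 (1R,6R)-4-methoxy-6-methyl-4-(10-phenyldecyl)-2,3,7-trioxabicyclo[4.3.0]nonan-8-one, via dioxane hydroxy ester 13 (not isolated)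
Conditions: Et2NH (0.5 equiv), CF3CH2OH, rt
Reagents that add atoms: none
Why: Reversible intramolecular 6-exo-trig peroxy-Michael addition of the hydroperoxide to the enoate should close the 1,2-dioxane, and only the adduct with the acetate arm cis to the tertiary hydroxyl can lactonize, so the (6R) centre funnels C1 to (R) through cis ring fusion.

Step 10
Reactants: 14 (1R,6R)-4-methoxy-6-methyl-4-(10-phenyldecyl)-2,3,7-trioxabicyclo[4.3.0]nonan-8-one
Product: 15 (1R,4R,6R)-4,6-dimethyl-4-(10-phenyldecyl)-2,3,7-trioxabicyclo[4.3.0]nonan-8-one (target)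
Conditions: Me3Al (3 equiv), CH2Cl2, −78 to −40 °C
Reagents that add atoms: trimethylaluminium (C[Al](C)C)
Why: Proposed new method: trimethylaluminium should ionize the methoxy group to the cyclic peroxycarbenium ion and deliver methyl to it, by analogy with Lewis-acid substitutions of 3-alkoxy-1,2-dioxanes by allylsilanes and silyl ketene acetals and with trialkylaluminium C-alkylation of cyclic oxocarbenium ions in peroxide-containing acetals; attack should be axial on the half-chair in which lactone oxygen O7 is pseudo-axial and C9 pseudo-equatorial, that is on the face syn to O7, which gives the (4R) peroxide carbon with the long chain equatorial.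

**Compound list**
1 | 11-phenylundecanoic acid | OC(=O)CCCCCCCCCCc1ccccc1 | starting material
2 | 11-phenylundecanoyl chloride | ClC(=O)CCCCCCCCCCc1ccccc1 | intermediate
3 | 11-phenylundecanal | O=CCCCCCCCCCCc1ccccc1 | intermediate
4 | (4R)-14-phenyltetradec-1-en-4-yl diisopinocampheylborinate | C=CC[C@H](OB([C@@H]1C[C@@H]2C[C@H]([C@H]1C)C2(C)C)[C@@H]1C[C@@H]2C[C@H]([C@H]1C)C2(C)C)CCCCCCCCCCc1ccccc1 | intermediate
5 | (R)-14-phenyltetradec-1-en-4-ol | C=CC[C@H](O)CCCCCCCCCCc1ccccc1 | intermediate
6 | methyl propiolate | C#CC(=O)OC | starting material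
7 | methyl (E)-3-{[(4R)-14-phenyltetradec-1-en-4-yl]oxy}prop-2-enoate | C=CC[C@H](O/C=C/C(=O)OC)CCCCCCCCCCc1ccccc1 | intermediate
8 | methyl (E)-3-{[(4R)-2-oxo-14-phenyltetradecan-4-yl]oxy}prop-2-enoate | CC(=O)C[C@H](O/C=C/C(=O)OC)CCCCCCCCCCc1ccccc1 | intermediate
9 | methyl 2-[(2S,3R,5R)-3-hydroxy-3-methyl-5-(10-phenyldecyl)oxolan-2-yl]acetate | COC(=O)C[C@@H]1O[C@H](CCCCCCCCCCc2ccccc2)C[C@@]1(C)O | intermediate
10 | methyl (2E,4R,6R)-4,6-dihydroxy-4-methyl-16-phenylhexadec-2-enoate | COC(=O)/C=C/[C@](C)(O)C[C@H](O)CCCCCCCCCCc1ccccc1 | intermediate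
11 | methyl (2E,4R)-4-hydroxy-4-methyl-6-oxo-16-phenylhexadec-2-enoate | COC(=O)/C=C/[C@](C)(O)CC(=O)CCCCCCCCCCc1ccccc1 | intermediate
12 | methyl (2E,4R)-6-hydroperoxy-4-hydroxy-6-methoxy-4-methyl-16-phenylhexadec-2-enoate (both epimers at the ketal carbon) | COC(=O)/C=C/[C@](C)(O)CC(OC)(OO)CCCCCCCCCCc1ccccc1 | intermediate
13 | methyl 2-[(3R,4R)-4-hydroxy-6-methoxy-4-methyl-6-(10-phenyldecyl)-1,2-dioxan-3-yl]acetate (both epimers at the ketal carbon) | COC(=O)C[C@H]1OOC(OC)(CCCCCCCCCCc2ccccc2)C[C@@]1(C)O | intermediate
14 | (1R,6R)-4-methoxy-6-methyl-4-(10-phenyldecyl)-2,3,7-trioxabicyclo[4.3.0]nonan-8-one (both epimers at the ketal carbon) | COC1(CCCCCCCCCCc2ccccc2)C[C@@]2(C)OC(=O)C[C@H]2OO1 | intermediate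
15 | (1R,4R,6R)-4,6-dimethyl-4-(10-phenyldecyl)-2,3,7-trioxabicyclo[4.3.0]nonan-8-one | C[C@@]1(CCCCCCCCCCc2ccccc2)C[C@@]2(C)OC(=O)C[C@H]2OO1 | target

**Totals:** 10 steps; longest linear sequence 10 steps.

**Steps most likely to fail**

Step 10 (methyl transfer to the peroxyketal). What may go wrong: ionization at the peroxide oxygen instead of the methoxy oxygen with ring opening, reduction of the O–O bond by the organoaluminium, or insufficient facial selectivity. Fallback with known chemistry: setting out from keto enoate 11, Wittig methylenation (Ph3P=CH2, THF, 0 °C) should give the methylidene ester F1. Mukaiyama–Isayama hydroperoxysilylation of its 1,1-disubstituted alkene (Co(thd)2, thd = 2,2,6,6-tetramethylheptane-3,5-dionate, O2, Et3SiH, 1,2-dichloroethane) should give the tertiary triethylsilyl peroxide F2 together with its epimer at the peroxide carbon, since the tertiary radical is trapped without facial control. Bu4NF/AcOH should free the hydroperoxide F3, and Et2NH in CF3CH2OH should close dioxane and lactone as in step 9. The route is rejoined at 15 after chromatographic removal of the epimer at the peroxide quaternary carbon.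

Step 9 (peroxy-Michael addition and lactonization). What may go wrong: base-induced Kornblum–DeLaMare fragmentation of the peroxide, or the trans adduct neither returning by retro-addition nor lactonizing. Fallback: setting out from oxolane 9, catalytic KOtBu in THF should equilibrate the acetate arm by retro-oxa-Michael/oxa-Michael addition and trap the cis isomer as the bicyclic ether lactone F4. LiN(SiMe3)2 at −78 °C followed by AcOH should open the ether ring by E1cB to the hydroxy butenolide F5, and Dess–Martin oxidation should give the keto butenolide F6. Urea–H2O2/Sc(OTf)3/MeOH should then give the hydroperoxy ketal F7, whose peroxy-Michael addition to the butenolide (Et2NH, CF3CH2OH) can only give the cis-fused bicycle. The route is rejoined at 14.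

Step 8 (perketalization). What may go wrong: acid-promoted retro-aldol cleavage or dehydration of the tertiary β-hydroxy ketone, or incomplete exchange at the ketone. Fallback: setting out from 11, Wittig methylenation should give the methylidene ester F8. Ozonolysis with a controlled dose of O3 in CH2Cl2–MeOH at −78 °C should cleave the electron-rich 1,1-disubstituted alkene in preference to the enoate, and the carbonyl oxide should be captured by methanol to give 12 directly, where the route is rejoined.

**Further compounds**
F1 | step 10 | methyl (2E,4R)-4-hydroxy-4-methyl-6-methylidene-16-phenylhexadec-2-enoate | COC(=O)/C=C/[C@](C)(O)CC(=C)CCCCCCCCCCc1ccccc1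
F2 | step 10 | methyl (2E,4R,6R)-4-hydroxy-4,6-dimethyl-16-phenyl-6-[(triethylsilyl)peroxy]hexadec-2-enoate | COC(=O)/C=C/[C@](C)(O)C[C@](C)(OO[Si](CC)(CC)CC)CCCCCCCCCCc1ccccc1
F3 | step 10 | methyl (2E,4R,6R)-6-hydroperoxy-4-hydroxy-4,6-dimethyl-16-phenylhexadec-2-enoate | COC(=O)/C=C/[C@](C)(O)C[C@](C)(OO)CCCCCCCCCCc1ccccc1
F4 | step 9 | (2R,3aR,6aR)-3a-methyl-2-(10-phenyldecyl)hexahydrofuro[3,2-b]furan-5-one | O=C1C[C@H]2O[C@H](CCCCCCCCCCc3ccccc3)C[C@@]2(C)O1
F5 | step 9 | (5R)-5-[(2R)-2-hydroxy-12-phenyldodecyl]-5-methylfuran-2(5H)-one | O=C1C=C[C@@](C)(C[C@H](O)CCCCCCCCCCc2ccccc2)O1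
F6 | step 9 | (5R)-5-methyl-5-(2-oxo-12-phenyldodecyl)furan-2(5H)-one | O=C1C=C[C@@](C)(CC(=O)CCCCCCCCCCc2ccccc2)O1
F7 | step 9 | (5R)-5-(2-hydroperoxy-2-methoxy-12-phenyldodecyl)-5-methylfuran-2(5H)-one | O=C1C=C[C@@](C)(CC(OC)(OO)CCCCCCCCCCc2ccccc2)O1
F8 | step 8 | methyl (2E,4R)-4-hydroxy-4-methyl-6-methylidene-16-phenylhexadec-2-enoate | COC(=O)/C=C/[C@](C)(O)CC(=C)CCCCCCCCCCc1ccccc1
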